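## Retrosynthetic overview

- The target is released in one flask from its tetraacetonide dimethyl ester (methyl esters cleaved first, then the four catechol ketals).
- The ring A–vinyl bond of the E-cinnamate arm is cut last: Heck reaction of an aryl bromide with the acrylate of protected methyl (R)-danshensuate.
- Key bond, ring A C2 to the α-carbon of the second caffeoyl unit: Meerwein aryl-radical addition of a 5-bromo-benzodioxole-4-diazonium ion to the α-carbon of fully assembled, protected methyl rosmarinate, then loss of H+ to the E-alkene (regiochemistry opposite to a Heck arylation).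
- Protected rosmarinate comes from a Heck reaction of bromocatechol acetonide with the same acrylate; the acrylate comes from copper-catalysed opening of methyl (R)-glycidate by the aryl Grignard reagent (source of both stereocenters) and acryloyl chloride.
- No ring of the target is built: all four benzene rings are catechol. The only rings formed are the four acetonide rings (first step), opened again in the last step.

Assumption: catechol, methyl (R)-glycidate and acryloyl chloride are bought, and operations run in one flask without isolation count as one step.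

## Route

Step 1
Reactants: 1 catechol
Product: 2 2,2-dimethyl-1,3-benzodioxole
Conditions: 2,2-dimethoxypropane, TsOH·H2O (cat.), toluene, reflux, MeOH removed (4 Å sieves in a Soxhlet)
Reagents that add atoms: 2,2-dimethoxypropane, COC(C)(C)OC
Why: Acid-catalysed transketalisation (acetonide formation) of the two adjacent phenolic OH groups, driven by removal of methanol.

Step 2
Reactants: 2 2,2-dimethyl-1,3-benzodioxole
Product: 3 5-bromo-2,2-dimethyl-1,3-benzodioxole
Conditions: NBS, DMF, 0 °C → rt
Reagents that add atoms: N-bromosuccinimide, O=C1CCC(=O)N1Br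
Why: Electrophilic aromatic bromination goes para to a ring oxygen (position 5), the activated and unhindered site.

Step 3
Reactants: 3 5-bromo-2,2-dimethyl-1,3-benzodioxole; 4 methyl (2R)-oxirane-2-carboxylate (methyl (R)-glycidate)
Product: 6 methyl (2R)-3-(2,2-dimethyl-1,3-benzodioxol-5-yl)-2-hydroxypropanoate, via Grignard reagent 5 (not isolated)
Conditions: Mg, THF, 40 °C; then CuBr·SMe2 (10 mol %), 4, THF, −40 → −20 °C; aq. NH4Cl
Reagents that add atoms: none
Why: Grignard formation, then copper-catalysed SN2 opening of the epoxide at its CH2 terminus; the C2–O bond is not touched, so the R configuration of 4 is carried unchanged into 6.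

Step 4
Reactants: 6 methyl (2R)-3-(2,2-dimethyl-1,3-benzodioxol-5-yl)-2-hydroxypropanoate; 7 acryloyl chloride
Product: 8 methyl (2R)-3-(2,2-dimethyl-1,3-benzodioxol-5-yl)-2-(prop-2-enoyloxy)propanoate
Conditions: Et3N, BHT (cat.), CH2Cl2, −20 → 0 °C
Reagents that add atoms: none
Why: Acylation of the secondary alcohol by an acid chloride (esterification); the stereocenter is not involved.

Step 5
Reactants: 3 5-bromo-2,2-dimethyl-1,3-benzodioxole; 8 methyl (2R)-3-(2,2-dimethyl-1,3-benzodioxol-5-yl)-2-(prop-2-enoyloxy)propanoate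
Product: 9 methyl (2R)-3-(2,2-dimethyl-1,3-benzodioxol-5-yl)-2-{[(2E)-3-(2,2-dimethyl-1,3-benzodioxol-5-yl)prop-2-enoyl]oxy}propanoate (protected methyl rosmarinate)
Conditions: Pd2(dba)3 (1.5 mol %), [HP(t-Bu)3]BF4 (6 mol %), Cy2NMe, dioxane, 70 °C
Reagents that add atoms: none
Why: Mizoroki–Heck reaction of the aryl bromide with the acrylate on zerovalent palladium; syn-insertion and syn-β-hydride elimination give the E-cinnamate, and the stereocenter is remote.

Step 6
Reactants: 3 5-bromo-2,2-dimethyl-1,3-benzodioxole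
Product: 13 5-bromo-2,2-dimethyl-1,3-benzodioxol-4-amine, via aryllithium 10 (not isolated), via lithium triazenide 11 (not isolated), via aryl azide 12 (not isolated)
Conditions: LiN(i-Pr)2 (LDA), THF, −78 °C; TsN3, −78 °C; aq. Na4P2O7, rt; then PPh3, THF/H2O, 50 °C
Reagents that add atoms: tosyl azide, Cc1ccc(cc1)S(=O)(=O)N=[N+]=[N-]
Why: Directed ortho-metalation removes the most acidic ring proton (flanked by oxygen and bromine); tosyl azide traps the aryllithium at −78 °C before LiBr loss to an aryne can start (electrophilic azide transfer through the triazenide), and Staudinger reduction gives the aniline.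

Step 7
Reactants: 13 5-bromo-2,2-dimethyl-1,3-benzodioxol-4-amine; 9 protected methyl rosmarinate
Product: 15 methyl (2R)-2-{[(2E)-2-(5-bromo-2,2-dimethyl-1,3-benzodioxol-4-yl)-3-(2,2-dimethyl-1,3-benzodioxol-5-yl)prop-2-enoyl]oxy}-3-(2,2-dimethyl-1,3-benzodioxol-5-yl)propanoate, via diazonium tosylate 14 (not isolated)
Conditions: 13 (2 equiv), t-BuONO, TsOH·H2O, MeCN, 0 °C; added to 9, CuCl (10 mol %), acetone/MeCN, 0 → 25 °C; then Et3N, 25 °C
Reagents that add atoms: none
Why: Meerwein arylation: monovalent copper reduces 14 to the aryl σ-radical, which adds to the carbon α to the ester of 9 (the known regiochemistry of radical arylation of cinnamates and coumarins, opposite to a Heck reaction) to give a dialkoxy-stabilised benzylic radical; divalent copper or a second diazonium ion oxidises this to the cation, and loss of the acidic α-proton gives the alkene with the β-aryl group trans to the ester (E), the only geometry that keeps the cinnamate planar because the doubly ortho-substituted ring A is twisted either way; the stereocenter of 9 is not touched.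

Step 8
Reactants: 15 bromo α-aryl cinnamate from step 7; 8 methyl (2R)-3-(2,2-dimethyl-1,3-benzodioxol-5-yl)-2-(prop-2-enoyloxy)propanoate
Product: 16 tetraacetonide dimethyl ester of salvianolic acid E (both stereocenters R; both alkenes E)
Conditions: 8 (1.5 equiv), Pd2(dba)3 (2.5 mol %), [HP(t-Bu)3]BF4 (10 mol %), Cy2NMe, dioxane, 90 °C
Reagents that add atoms: none
Why: Mizoroki–Heck reaction at the remaining C–Br bond with a bulky electron-rich phosphine that tolerates the ortho substituent; the trisubstituted alkene is inert, the new alkene forms E, and no stereocenter is touched.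

Step 9
Reactants: 16 tetraacetonide dimethyl ester of salvianolic acid E
Product: 18 salvianolic acid E, via tetraacetonide diacid 17 (not isolated)
Conditions: Me3SnOH (10 equiv), ClCH2CH2Cl, 80 °C; evaporate; then TFA/H2O 9:1, 0 °C → rt, argon; reverse-phase HPLC
Reagents that add atoms: trimethyltin hydroxide, C[Sn](C)(C)O
Why: Organotin-mediated hydrolysis cleaves the two unhindered methyl esters and leaves the hindered, conjugated secondary esters and the α-stereocenters alone; acid-catalysed ketal hydrolysis then frees the four catechols without touching alkenes or stereocenters.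

## Compound list

1 | catechol | Oc1ccccc1O | starting material
2 | 2,2-dimethyl-1,3-benzodioxole | CC1(C)Oc2ccccc2O1 | intermediate
3 | 5-bromo-2,2-dimethyl-1,3-benzodioxole | CC1(C)Oc2ccc(Br)cc2O1 | intermediate
4 | methyl (2R)-oxirane-2-carboxylate (methyl (R)-glycidate) | COC(=O)[C@H]1CO1 | starting material
5 | (2,2-dimethyl-1,3-benzodioxol-5-yl)magnesium bromide (not isolated) | CC1(C)Oc2ccc([Mg]Br)cc2O1 | intermediate
6 | methyl (2R)-3-(2,2-dimethyl-1,3-benzodioxol-5-yl)-2-hydroxypropanoate | COC(=O)[C@H](O)Cc1ccc2OC(C)(C)Oc2c1 | intermediate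
7 | acryloyl chloride | C=CC(=O)Cl | starting material
8 | methyl (2R)-3-(2,2-dimethyl-1,3-benzodioxol-5-yl)-2-(prop-2-enoyloxy)propanoate | COC(=O)[C@H](OC(=O)C=C)Cc1ccc2OC(C)(C)Oc2c1 | intermediate
9 | methyl (2R)-3-(2,2-dimethyl-1,3-benzodioxol-5-yl)-2-{[(2E)-3-(2,2-dimethyl-1,3-benzodioxol-5-yl)prop-2-enoyl]oxy}propanoate | COC(=O)[C@H](OC(=O)/C=C/c1ccc2OC(C)(C)Oc2c1)Cc1ccc2OC(C)(C)Oc2c1 | intermediate
10 | (5-bromo-2,2-dimethyl-1,3-benzodioxol-4-yl)lithium (not isolated) | [Li]c1c(Br)ccc2OC(C)(C)Oc12 | intermediate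
11 | lithium 1-(5-bromo-2,2-dimethyl-1,3-benzodioxol-4-yl)-3-tosyltriazenide (not isolated) | [Li+].Cc1ccc(cc1)S(=O)(=O)[N-]N=Nc1c(Br)ccc2OC(C)(C)Oc12 | intermediate
12 | 4-azido-5-bromo-2,2-dimethyl-1,3-benzodioxole (not isolated) | [N-]=[N+]=Nc1c(Br)ccc2OC(C)(C)Oc12 | intermediate
13 | 5-bromo-2,2-dimethyl-1,3-benzodioxol-4-amine | Nc1c(Br)ccc2OC(C)(C)Oc12 | intermediate
14 | 5-bromo-2,2-dimethyl-1,3-benzodioxole-4-diazonium 4-methylbenzenesulfonate (not isolated) | N#[N+]c1c(Br)ccc2OC(C)(C)Oc12.Cc1ccc(cc1)S(=O)(=O)[O-] | intermediate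
15 | methyl (2R)-2-{[(2E)-2-(5-bromo-2,2-dimethyl-1,3-benzodioxol-4-yl)-3-(2,2-dimethyl-1,3-benzodioxol-5-yl)prop-2-enoyl]oxy}-3-(2,2-dimethyl-1,3-benzodioxol-5-yl)propanoate | COC(=O)[C@H](OC(=O)/C(=C/c1ccc2OC(C)(C)Oc2c1)c1c(Br)ccc2OC(C)(C)Oc12)Cc1ccc2OC(C)(C)Oc2c1 | intermediate
16 | tetraacetonide dimethyl ester of salvianolic acid E: methyl (2R)-3-(2,2-dimethyl-1,3-benzodioxol-5-yl)-2-{[(2E)-3-{4-[(1E)-2-(2,2-dimethyl-1,3-benzodioxol-5-yl)-1-({[(2R)-3-(2,2-dimethyl-1,3-benzodioxol-5-yl)-1-methoxy-1-oxopropan-2-yl]oxy}carbonyl)ethenyl]-2,2-dimethyl-1,3-benzodioxol-5-yl}prop-2-enoyl]oxy}propanoate | O=C(/C=C/c1ccc2OC(C)(C)Oc2c1/C(=C\c1ccc2OC(C)(C)Oc2c1)C(=O)O[C@H](Cc1ccc2OC(C)(C)Oc2c1)C(=O)OC)O[C@H](Cc1ccc2OC(C)(C)Oc2c1)C(=O)OC | intermediate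
17 | tetraacetonide of salvianolic acid E (free diacid; both stereocenters R; both alkenes E; not isolated) | O=C(/C=C/c1ccc2OC(C)(C)Oc2c1/C(=C\c1ccc2OC(C)(C)Oc2c1)C(=O)O[C@H](Cc1ccc2OC(C)(C)Oc2c1)C(=O)O)O[C@H](Cc1ccc2OC(C)(C)Oc2c1)C(=O)O | intermediate
18 | salvianolic acid E | O=C(/C=C/c1ccc(O)c(O)c1/C(=C\c1ccc(O)c(O)c1)C(=O)O[C@H](Cc1ccc(O)c(O)c1)C(=O)O)O[C@H](Cc1ccc(O)c(O)c1)C(=O)O | target

## Step count and risks

Total step count: 9. Longest linear sequence: 8 steps (steps 1, 2, 3, 4, 5, 7, 8, 9); step 6 is a one-step branch from 3.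

Steps most likely to fail:

Step 7. This is an intermolecular Meerwein arylation with a hindered aryl radical on a fully functionalised acceptor. Sandmeyer-type loss of the diazonium, radical arylation of the benzodioxole rings and an E/Z mixture can all lower the yield. The fallback replaces the oxidative arylation of an alkene by a reductive radical hydroarylation of an alkyne; it sets out from 3 and 6 and comes back to the route at 15. Aryllithium 10 (from 3 with LDA as in step 6) is quenched with I2 at −78 °C to give 5-bromo-4-iodo-2,2-dimethyl-1,3-benzodioxole F1. Bromide 3 is coupled with propiolic acid (PdCl2(PPh3)2, dppb, DBU, DMSO, 50 °C) to give 3-(2,2-dimethyl-1,3-benzodioxol-5-yl)prop-2-ynoic acid F2. Esterification of F2 with alcohol 6 (DCC, DMAP cat., CH2Cl2, 0 °C) gives methyl (2R)-3-(2,2-dimethyl-1,3-benzodioxol-5-yl)-2-{[3-(2,2-dimethyl-1,3-benzodioxol-5-yl)prop-2-ynoyl]oxy}propanoate F3. Slow addition of Bu3SnH with AIBN in benzene at 80 °C to F1 and excess F3 takes iodine, not bromine, from F1; the aryl radical adds to the alkyne carbon α to the ester, and the linear α-aryl vinyl radical takes hydrogen on the side away from ring A, which gives 15 directly for step 8.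

Step 6. The ortho-bromoaryllithium can lose LiBr to an aryne, and azide transfer from tosyl azide to a hindered aryllithium can stall at the triazenide. The fallback brings in nitrogen by a rearrangement at carbon and not by an electrophilic nitrogen reagent; it sets out from 3 and comes back at 13. Aryllithium 10 is trapped with CO2 at −78 °C (then aq. HCl) to give 5-bromo-2,2-dimethyl-1,3-benzodioxole-4-carboxylic acid F4. DPPA and Et3N in toluene convert F4 to 5-bromo-2,2-dimethyl-1,3-benzodioxole-4-carbonyl azide F5, which on warming to 80 °C rearranges (Curtius) to 5-bromo-4-isocyanato-2,2-dimethyl-1,3-benzodioxole F6. Aqueous KOH in THF hydrolyses F6 to aniline 13.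

Step 9. The methyl ester cleavage must spare two internal esters, and the free product can lactonise onto the ring A phenol or cyclise in strong acid if left too long. The fallback reverses the order and uses an enzyme for the ester cleavage; it sets out from 16 and comes back at 18. Brief TFA/H2O treatment of 16 at 0 °C removes the four acetonides to give salvianolic acid E dimethyl ester F7. Pig liver esterase in pH 7 phosphate buffer with a little DMSO under argon then hydrolyses only the two unhindered methyl esters of F7 to give 18.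

## Further compounds

F1 | step 7 | 5-bromo-4-iodo-2,2-dimethyl-1,3-benzodioxole | Ic1c(Br)ccc2OC(C)(C)Oc12
F2 | step 7 | 3-(2,2-dimethyl-1,3-benzodioxol-5-yl)prop-2-ynoic acid | OC(=O)C#Cc1ccc2OC(C)(C)Oc2c1
F3 | step 7 | methyl (2R)-3-(2,2-dimethyl-1,3-benzodioxol-5-yl)-2-{[3-(2,2-dimethyl-1,3-benzodioxol-5-yl)prop-2-ynoyl]oxy}propanoate | COC(=O)[C@H](OC(=O)C#Cc1ccc2OC(C)(C)Oc2c1)Cc1ccc2OC(C)(C)Oc2c1
F4 | step 6 | 5-bromo-2,2-dimethyl-1,3-benzodioxole-4-carboxylic acid | OC(=O)c1c(Br)ccc2OC(C)(C)Oc12
F5 | step 6 | 5-bromo-2,2-dimethyl-1,3-benzodioxole-4-carbonyl azide | [N-]=[N+]=NC(=O)c1c(Br)ccc2OC(C)(C)Oc12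
F6 | step 6 | 5-bromo-4-isocyanato-2,2-dimethyl-1,3-benzodioxole | O=C=Nc1c(Br)ccc2OC(C)(C)Oc12
F7 | step 9 | salvianolic acid E dimethyl ester | O=C(/C=C/c1ccc(O)c(O)c1/C(=C\c1ccc(O)c(O)c1)C(=O)O[C@H](Cc1ccc(O)c(O)c1)C(=O)OC)O[C@H](Cc1ccc(O)c(O)c1)C(=O)OC
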